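The 1,2‑dioxane (O1–O2–C3–C4–C5–C6) is disconnected at C5–C6, exploiting that C6 is a fully substituted, peroxide‑bearing ring carbon, i.e. a latent ketone at the peroxycarbenium oxidation level. An allylic hydroperoxide carrying the C3 stereocentre and a 2‑(silylmethyl)allyl nucleophile is joined to the ketal of a C6–C9 methyl ketone as a mixed monoperoxyketal. Ionisation and intramolecular Hosomi–Sakurai attack of C5 on C6 then closes the ring, sets the quaternary C6 centre and leaves a C4 exo‑methylene, which diimide converts into the C4 methyl stereocentre. A late Julia–Kocienski olefination (C9=C10) appends the styrenyl side chain.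

Key step: step 9

Remark: numbering used is O1, O2, C3 (CH2CO2H arm), C4 (CH3), C5, C6 (CH3 and side chain C7–C14, phenyl on C14); the target is (3S,4S,6R,8R,12S).

**Ketone fragment (C6–C9)**

Step 1
Reactants: 1 (S)-3-bromo-2-methylpropan-1-ol
Product: 2 (S)-(3-bromo-2-methylpropoxy)(tert-butyl)diphenylsilane
Conditions: TBDPSCl, imidazole, CH2Cl2, 0 °C to rt
Reagents that add atoms: tert-butyl(chloro)diphenylsilane, CC(C)(C)[Si](Cl)(c1ccccc1)c1ccccc1
Why: Imidazole-promoted silylation of the primary alcohol; the stereocentre is not touched.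

Step 2
Reactants: 2 (S)-(3-bromo-2-methylpropoxy)(tert-butyl)diphenylsilane
Product: 4 (R)-5-[(tert-butyldiphenylsilyl)oxy]-4-methylpentan-2-one, via Grignard reagent 3 (not isolated)
Conditions: Mg turnings (I2 cat.), THF, 45 °C; then MeC(=O)N(OMe)Me, 0 °C; aq. NH4Cl
Reagents that add atoms: N-methoxy-N-methylacetamide, CC(=O)N(C)OC
Why: Grignard formation and Weinreb ketone synthesis, where the chelated tetrahedral intermediate prevents over-addition; the stereocentre is β to magnesium and is retained (the descriptor changes only by priority).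

Step 3
Reactants: 4 (R)-5-[(tert-butyldiphenylsilyl)oxy]-4-methylpentan-2-one
Product: 5 (R)-tert-butyl[(4,4-dimethoxy-2-methylpentyl)oxy]diphenylsilane
Conditions: HC(OMe)3, MeOH, PPTS (cat.), rt
Reagents that add atoms: trimethyl orthoformate, COC(OC)OC; methanol, CO
Why: Acid-catalysed ketalisation driven by the orthoformate as water scavenger; the TBDPS ether is stable to these conditions.

**Hydroperoxide fragment (C1–C5)**

Step 4
Reactants: 6 2-[(trimethylsilyl)methyl]prop-2-en-1-ol
Product: 7 2-[(trimethylsilyl)methyl]prop-2-enal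
Conditions: MnO2 (activated, excess), CH2Cl2, rt; filtered solution used directly
Reagents that add atoms: none
Why: Neutral allylic oxidation with MnO2, which spares the acid-sensitive allylsilane.

Step 5
Reactants: 8 (R)-2-hydroxy-1,2,2-triphenylethyl acetate (HYTRA); 7 2-[(trimethylsilyl)methyl]prop-2-enal
Product: 9 (R)-2-hydroxy-1,2,2-triphenylethyl (R)-3-hydroxy-4-[(trimethylsilyl)methyl]pent-4-enoate
Conditions: 8, LiN(iPr)2 (2.1 equiv), THF, −78 to 0 °C; then 7, −78 °C; aq. NH4Cl
Reagents that add atoms: none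
Why: Auxiliary-controlled acetate aldol addition of the doubly lithiated HYTRA ester (1,2-addition to the enal); the triphenylglycol unit shields one enolate face so that the (3R)-carbinol should form, as with other α-branched aldehydes.

Step 6
Reactants: 9 (R)-2-hydroxy-1,2,2-triphenylethyl (R)-3-hydroxy-4-[(trimethylsilyl)methyl]pent-4-enoate
Product: 10 methyl (R)-3-hydroxy-4-[(trimethylsilyl)methyl]pent-4-enoate
Conditions: K2CO3 (cat.), MeOH, 0 °C to rt
Reagents that add atoms: methanol, CO
Why: Base-catalysed transesterification releases the methyl ester and the recoverable auxiliary diol without touching the carbinol centre.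

Step 7
Reactants: 10 methyl (R)-3-hydroxy-4-[(trimethylsilyl)methyl]pent-4-enoate
Product: 12 methyl (S)-3-hydroperoxy-4-[(trimethylsilyl)methyl]pent-4-enoate, via allylic mesylate 11 (not isolated)
Conditions: MsCl, Et3N, CH2Cl2, −65 °C; then anhydrous H2O2 (excess) in Et2O, −110 to −78 °C
Reagents that add atoms: hydrogen peroxide, OO (methanesulfonyl chloride, CS(=O)(=O)Cl, leaves atoms only in 11)
Why: Sulfonylation followed by SN2 perhydrolysis with neutral H2O2, which inverts C3 (R to S); the very low temperature and absence of base are chosen to suppress ionisation, SN2′ attack and E1cB elimination.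

**Union, ring closure and core elaboration**

Step 8
Reactants: 12 methyl (S)-3-hydroperoxy-4-[(trimethylsilyl)methyl]pent-4-enoate; 5 (R)-tert-butyl[(4,4-dimethoxy-2-methylpentyl)oxy]diphenylsilane
Product: 13 methyl (3S)-3-({(4R)-5-[(tert-butyldiphenylsilyl)oxy]-2-methoxy-4-methylpentan-2-yl}peroxy)-4-[(trimethylsilyl)methyl]pent-4-enoate (both epimers at the ketal carbon)
Conditions: PPTS (cat.), CH2Cl2, 5 Å sieves, 0 °C to rt (5 in excess)
Reagents that add atoms: none
Why: Acid-catalysed transketalisation exchanges one methoxy group of the ketal for the hydroperoxide (mixed monoperoxyketal formation); the new ketal centre forms as a mixture, which is irrelevant because it is ionised in the next step.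

Step 9
Reactants: 13 methyl (3S)-3-({(4R)-5-[(tert-butyldiphenylsilyl)oxy]-2-methoxy-4-methylpentan-2-yl}peroxy)-4-[(trimethylsilyl)methyl]pent-4-enoate
Product: 14 methyl 2-[(3S,6R)-6-{(R)-3-[(tert-butyldiphenylsilyl)oxy]-2-methylpropyl}-6-methyl-4-methylidene-1,2-dioxan-3-yl]acetate
Conditions: Me3SiOSO2CF3 (0.3 equiv), CH2Cl2, −78 °C; pyridine then aq. NaHCO3
Reagents that add atoms: none
Why: The silyl triflate removes the methoxy group of 13 to give the peroxycarbenium ion C6=O1(+)–O2, which is attacked intramolecularly by the terminal CH2 (C5) of the 2-(silylmethyl)allyl unit; loss of Me3Si from the β-silyl cation regenerates the silyl triflate and leaves the C4 exo-methylene (intramolecular Hosomi–Sakurai reaction). The closest known reaction types are the Lewis-acid-mediated cyclisation of unsaturated monoperoxyketals to cyclic peroxides through peroxycarbenium ions and the silyl-modified Sakurai/Prins synthesis of 4-methylenetetrahydropyrans. The dioxane closes in a 6-endo-trig mode with respect to both the C4=C5 nucleophile and the C6=O1 electrophile, through a chair-like transition state with silicon anti to the forming bond. The new C6 stereocentre is controlled by the C3 stereocentre: the acetate arm at C3 sits pseudo-axial to avoid allylic strain with the in-plane CH2SiMe3 group, and the peroxycarbenium ion reacts in its E form with the larger CH2CH(CH3)CH2OSi arm equatorial, which places the two arms cis (6R). The step needs chemoselective ionisation of C–OMe rather than C–OO (secured by the more basic, unhindered methoxy oxygen and the low temperature) and facial selectivity at C6, which rests only on the size difference between CH3 and the β-branched arm and is therefore expected to be modest, so the minor C6 epimer would be removed by chromatography here.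

Step 10
Reactants: 14 methyl 2-[(3S,6R)-6-{(R)-3-[(tert-butyldiphenylsilyl)oxy]-2-methylpropyl}-6-methyl-4-methylidene-1,2-dioxan-3-yl]acetate
Product: 15 methyl 2-[(3S,4S,6R)-6-{(R)-3-[(tert-butyldiphenylsilyl)oxy]-2-methylpropyl}-4,6-dimethyl-1,2-dioxan-3-yl]acetate
Conditions: KO2CN=NCO2K (excess), AcOH, MeOH/CH2Cl2, 0 °C to rt
Reagents that add atoms: none
Why: Diimide reduction (concerted syn transfer of H2, inert to the O–O bond); delivery to the exo-methylene face anti to the adjacent C3 acetate arm (equatorial approach on the conformer with that arm equatorial) should give the 3,4-cis C4 (S) centre.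

Step 11
Reactants: 15 methyl 2-[(3S,4S,6R)-6-{(R)-3-[(tert-butyldiphenylsilyl)oxy]-2-methylpropyl}-4,6-dimethyl-1,2-dioxan-3-yl]acetate
Product: 16 methyl 2-[(3S,4S,6R)-6-[(R)-3-hydroxy-2-methylpropyl]-4,6-dimethyl-1,2-dioxan-3-yl]acetate
Conditions: HF·pyridine, pyridine/THF, 0 °C to rt
Reagents that add atoms: none
Why: Fluoride-mediated silyl ether cleavage under buffered, non-basic conditions, so the β-peroxy ester is not opened by retro-oxa-Michael reaction.

Step 12
Reactants: 16 methyl 2-[(3S,4S,6R)-6-[(R)-3-hydroxy-2-methylpropyl]-4,6-dimethyl-1,2-dioxan-3-yl]acetate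
Product: 17 methyl 2-[(3S,4S,6S)-4,6-dimethyl-6-[(R)-2-methyl-3-oxopropyl]-1,2-dioxan-3-yl]acetate
Conditions: Dess–Martin periodinane, NaHCO3, CH2Cl2, 0 °C
Reagents that add atoms: none
Why: Dess–Martin oxidation under buffered neutral conditions leaves the peroxide, the ester and the α-stereocentre (C8) intact; the C6 descriptor changes only by priority.

**Sulfone fragment (C10–C14)**

Step 13
Reactants: 18 (E)-but-2-enal
Product: 19 rac-(E)-1-phenylbut-2-en-1-ol
Conditions: PhMgBr, THF, −78 to 0 °C; aq. NH4Cl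
Reagents that add atoms: phenylmagnesium bromide, Br[Mg]c1ccccc1
Why: 1,2-Grignard addition to the enal at low temperature gives the racemic allylic alcohol.

Step 14
Reactants: 19 rac-(E)-1-phenylbut-2-en-1-ol
Product: 20 (R,E)-1-phenylbut-2-en-1-ol
Conditions: Ti(OiPr)4 (cat.), D-(−)-diisopropyl tartrate, tBuOOH (0.6 equiv), 4 Å sieves, CH2Cl2, −20 °C
Reagents that add atoms: none
Why: Sharpless kinetic resolution; with the D-(−)-tartrate the (S)-alcohol is the matched, fast-epoxidised enantiomer, so the (R)-alcohol is recovered.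

Step 15
Reactants: 20 (R,E)-1-phenylbut-2-en-1-ol
Product: 22 ethyl (S,E)-3-methyl-5-phenylpent-4-enoate, via ketene acetal 21 (not isolated)
Conditions: MeC(OEt)3, EtCO2H (cat.), 140 °C, EtOH distilled off
Reagents that add atoms: triethyl orthoacetate, CCOC(C)(OCC)OCC
Why: Johnson–Claisen rearrangement; the chair transition state with phenyl equatorial transfers the carbinol configuration suprafacially to the new C–C bond, giving the (E)-styrene and the (S)-methyl stereocentre (C12).

Step 16
Reactants: 22 ethyl (S,E)-3-methyl-5-phenylpent-4-enoate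
Product: 23 (S,E)-3-methyl-5-phenylpent-4-en-1-ol
Conditions: LiAlH4, THF, 0 °C
Reagents that add atoms: none
Why: Hydride reduction of the ester to the primary alcohol; the alkene and the stereocentre are not affected.

Step 17
Reactants: 23 (S,E)-3-methyl-5-phenylpent-4-en-1-ol
Product: 24 5-{[(S,E)-3-methyl-5-phenylpent-4-en-1-yl]sulfanyl}-1-phenyl-1H-tetrazole
Conditions: 1-phenyl-1H-tetrazole-5-thiol, PPh3, DIAD, THF, 0 °C to rt
Reagents that add atoms: 1-phenyl-1H-tetrazole-5-thiol, Sc1nnnn1-c1ccccc1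
Why: Mitsunobu thioetherification of the primary alcohol with the acidic tetrazole thiol.

Step 18
Reactants: 24 5-{[(S,E)-3-methyl-5-phenylpent-4-en-1-yl]sulfanyl}-1-phenyl-1H-tetrazole
Product: 25 5-{[(S,E)-3-methyl-5-phenylpent-4-en-1-yl]sulfonyl}-1-phenyl-1H-tetrazole
Conditions: (NH4)6Mo7O24·4H2O (cat.), 30% H2O2, EtOH, 0 °C to rt
Reagents that add atoms: hydrogen peroxide, OO
Why: Molybdate-catalysed sulfide-to-sulfone oxidation, which is chemoselective for sulfur over the styrenyl alkene.

**Fragment coupling and end game**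

Step 19
Reactants: 25 5-{[(S,E)-3-methyl-5-phenylpent-4-en-1-yl]sulfonyl}-1-phenyl-1H-tetrazole; 17 methyl 2-[(3S,4S,6S)-4,6-dimethyl-6-[(R)-2-methyl-3-oxopropyl]-1,2-dioxan-3-yl]acetate
Product: 26 methyl 2-[(3S,4S,6R)-6-[(2R,3E,6S,7E)-2,6-dimethyl-8-phenylocta-3,7-dien-1-yl]-4,6-dimethyl-1,2-dioxan-3-yl]acetate
Conditions: 25, KN(SiMe3)2, DME, −60 °C; then 17, −60 °C to rt
Reagents that add atoms: none
Why: Julia–Kocienski olefination; the premetalated sulfone adds to the α-branched aldehyde and Smiles rearrangement with loss of SO2 and tetrazolate gives the (E)-C9=C10 alkene, while no free base meets the peroxide or the epimerisable aldehyde.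

Step 20
Reactants: 26 methyl 2-[(3S,4S,6R)-6-[(2R,3E,6S,7E)-2,6-dimethyl-8-phenylocta-3,7-dien-1-yl]-4,6-dimethyl-1,2-dioxan-3-yl]acetate
Product: 27 2-[(3S,4S,6R)-6-[(2R,3E,6S,7E)-2,6-dimethyl-8-phenylocta-3,7-dien-1-yl]-4,6-dimethyl-1,2-dioxan-3-yl]acetic acid (CNP0179089.2)
Conditions: LiOH, THF/H2O, 0 °C; then cold 1 M HCl to pH 3
Reagents that add atoms: lithium hydroxide, [Li+].[OH-]
Why: Mild saponification of the methyl ester at low temperature, to limit retro-oxa-Michael opening of the β-peroxy ester.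

**Compound list**

1 | (S)-3-bromo-2-methylpropan-1-ol | BrC[C@@H](C)CO | starting material
2 | (S)-(3-bromo-2-methylpropoxy)(tert-butyl)diphenylsilane | BrC[C@@H](C)CO[Si](c1ccccc1)(c1ccccc1)C(C)(C)C | intermediate
3 | [(S)-3-[(tert-butyldiphenylsilyl)oxy]-2-methylpropyl]magnesium bromide | Br[Mg]C[C@@H](C)CO[Si](c1ccccc1)(c1ccccc1)C(C)(C)C | intermediate
4 | (R)-5-[(tert-butyldiphenylsilyl)oxy]-4-methylpentan-2-one | CC(=O)C[C@@H](C)CO[Si](c1ccccc1)(c1ccccc1)C(C)(C)C | intermediate
5 | (R)-tert-butyl[(4,4-dimethoxy-2-methylpentyl)oxy]diphenylsilane | COC(C)(OC)C[C@@H](C)CO[Si](c1ccccc1)(c1ccccc1)C(C)(C)C | intermediate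
6 | 2-[(trimethylsilyl)methyl]prop-2-en-1-ol | C=C(CO)C[Si](C)(C)C | starting material
7 | 2-[(trimethylsilyl)methyl]prop-2-enal | C=C(C=O)C[Si](C)(C)C | intermediate
8 | (R)-2-hydroxy-1,2,2-triphenylethyl acetate | CC(=O)O[C@H](c1ccccc1)C(O)(c1ccccc1)c1ccccc1 | starting material
9 | (R)-2-hydroxy-1,2,2-triphenylethyl (R)-3-hydroxy-4-[(trimethylsilyl)methyl]pent-4-enoate | C=C(C[Si](C)(C)C)[C@H](O)CC(=O)O[C@H](c1ccccc1)C(O)(c1ccccc1)c1ccccc1 | intermediate
10 | methyl (R)-3-hydroxy-4-[(trimethylsilyl)methyl]pent-4-enoate | C=C(C[Si](C)(C)C)[C@H](O)CC(=O)OC | intermediate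
11 | methyl (R)-3-[(methylsulfonyl)oxy]-4-[(trimethylsilyl)methyl]pent-4-enoate | C=C(C[Si](C)(C)C)[C@H](OS(C)(=O)=O)CC(=O)OC | intermediate
12 | methyl (S)-3-hydroperoxy-4-[(trimethylsilyl)methyl]pent-4-enoate | C=C(C[Si](C)(C)C)[C@@H](OO)CC(=O)OC | intermediate
13 | methyl (3S)-3-({(4R)-5-[(tert-butyldiphenylsilyl)oxy]-2-methoxy-4-methylpentan-2-yl}peroxy)-4-[(trimethylsilyl)methyl]pent-4-enoate (both epimers at the ketal carbon) | C=C(C[Si](C)(C)C)[C@@H](OOC(C)(OC)C[C@@H](C)CO[Si](c1ccccc1)(c1ccccc1)C(C)(C)C)CC(=O)OC | intermediate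
14 | methyl 2-[(3S,6R)-6-{(R)-3-[(tert-butyldiphenylsilyl)oxy]-2-methylpropyl}-6-methyl-4-methylidene-1,2-dioxan-3-yl]acetate | CC(C)(C)[Si](c1ccccc1)(c1ccccc1)OC[C@H](C)C[C@]1(C)CC(=C)[C@H](CC(=O)OC)OO1 | intermediate
15 | methyl 2-[(3S,4S,6R)-6-{(R)-3-[(tert-butyldiphenylsilyl)oxy]-2-methylpropyl}-4,6-dimethyl-1,2-dioxan-3-yl]acetate | CC(C)(C)[Si](c1ccccc1)(c1ccccc1)OC[C@H](C)C[C@]1(C)C[C@H](C)[C@H](CC(=O)OC)OO1 | intermediate
16 | methyl 2-[(3S,4S,6R)-6-[(R)-3-hydroxy-2-methylpropyl]-4,6-dimethyl-1,2-dioxan-3-yl]acetate | OC[C@H](C)C[C@]1(C)C[C@H](C)[C@H](CC(=O)OC)OO1 | intermediate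
17 | methyl 2-[(3S,4S,6S)-4,6-dimethyl-6-[(R)-2-methyl-3-oxopropyl]-1,2-dioxan-3-yl]acetate | O=C[C@H](C)C[C@]1(C)C[C@H](C)[C@H](CC(=O)OC)OO1 | intermediate
18 | (E)-but-2-enal | C/C=C/C=O | starting material
19 | rac-(E)-1-phenylbut-2-en-1-ol | C/C=C/C(O)c1ccccc1 | intermediate
20 | (R,E)-1-phenylbut-2-en-1-ol | C/C=C/[C@@H](O)c1ccccc1 | intermediate
21 | 1-ethoxy-1-{[(1R,2E)-1-phenylbut-2-en-1-yl]oxy}ethene | C=C(OCC)O[C@H](/C=C/C)c1ccccc1 | intermediate
22 | ethyl (S,E)-3-methyl-5-phenylpent-4-enoate | C[C@H](/C=C/c1ccccc1)CC(=O)OCC | intermediate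
23 | (S,E)-3-methyl-5-phenylpent-4-en-1-ol | C[C@H](/C=C/c1ccccc1)CCO | intermediate
24 | 5-{[(S,E)-3-methyl-5-phenylpent-4-en-1-yl]sulfanyl}-1-phenyl-1H-tetrazole | C[C@H](/C=C/c1ccccc1)CCSc1nnnn1-c1ccccc1 | intermediate
25 | 5-{[(S,E)-3-methyl-5-phenylpent-4-en-1-yl]sulfonyl}-1-phenyl-1H-tetrazole | C[C@H](/C=C/c1ccccc1)CCS(=O)(=O)c1nnnn1-c1ccccc1 | intermediate
26 | methyl 2-[(3S,4S,6R)-6-[(2R,3E,6S,7E)-2,6-dimethyl-8-phenylocta-3,7-dien-1-yl]-4,6-dimethyl-1,2-dioxan-3-yl]acetate | C[C@H](/C=C/c1ccccc1)C/C=C/[C@H](C)C[C@]1(C)C[C@H](C)[C@H](CC(=O)OC)OO1 | intermediate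
27 | 2-[(3S,4S,6R)-6-[(2R,3E,6S,7E)-2,6-dimethyl-8-phenylocta-3,7-dien-1-yl]-4,6-dimethyl-1,2-dioxan-3-yl]acetic acid | C[C@H](/C=C/c1ccccc1)C/C=C/[C@H](C)C[C@]1(C)C[C@H](C)[C@H](CC(=O)O)OO1 | target

**Count**

Total steps: 20. Longest linear sequence: 11 (steps 4–12, 19, 20).

**Steps most likely to fail**

Step 9 (ring closure). What may go wrong is poor facial selectivity at C6, or ionisation with loss of the peroxide instead of methoxide. The fallback builds the ring by C–O instead of C–C bond formation and sets out from ketone 4.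
- KN(SiMe3)2 and PhNTf2 give the less substituted enol triflate (R)-5-[(tert-butyldiphenylsilyl)oxy]-4-methylpent-1-en-2-yl trifluoromethanesulfonate F1.
- The known building block methyl (R,E)-5-iodo-4-methylpent-2-enoate F2 is converted with zinc dust into [(2R,3E)-5-methoxy-2-methyl-5-oxopent-3-en-1-yl]zinc iodide F3.
- Negishi coupling of F1 with F3 (Pd(PPh3)4) gives methyl (2E,4S,8R)-9-[(tert-butyldiphenylsilyl)oxy]-4,8-dimethyl-6-methylidenenon-2-enoate F4.
- Mukaiyama–Isayama peroxidation of the 1,1-disubstituted alkene (Co(thd)2, O2, Et3SiH) gives methyl (2E,4S,8R)-9-[(tert-butyldiphenylsilyl)oxy]-4,6,8-trimethyl-6-[(triethylsilyl)peroxy]non-2-enoate F5.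
- HCl in MeOH frees methyl (2E,4S,8R)-9-[(tert-butyldiphenylsilyl)oxy]-6-hydroperoxy-4,6,8-trimethylnon-2-enoate F6.
- Et2NH in CF3CH2OH closes the dioxane by intramolecular oxa-Michael addition, and chromatographic separation of the ring diastereomers comes back to the route at 15. C4 is then preset by F2, so step 10 is not needed on this path.

Step 7 (allylic perhydrolysis). What may go wrong is ionisation of the allylic mesylate (loss of configuration, SN2′ transposition) and E1cB loss of the β-sulfonyloxy ester. The fallback resolves the hydroperoxide instead of relying on a stereospecific displacement and sets out from 12 of eroded enantiopurity.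
- PPTS-catalysed addition to the 2-propenyl ether of (1R,2S)-2-phenylcyclohexan-1-ol F7 gives diastereomeric perketals.
- Chromatography isolates methyl (S)-3-[(2-{[(1R,2S)-2-phenylcyclohexyl]oxy}propan-2-yl)peroxy]-4-[(trimethylsilyl)methyl]pent-4-enoate F8.
- AcOH/THF/H2O then returns configurationally pure 12.

Step 10 (C4 reduction). What may go wrong is poor facial selectivity, with hydrogen delivered syn to the C3 arm to give the C4 epimer. The fallback sets out from 14.
- The exo-methylene is moved into the ring by hydrogen-atom-transfer isomerisation (chloro[N,N′-bis(3,5-di-tert-butylsalicylidene)-1,2-cyclohexanediaminato]cobalt, PhSiH3), giving methyl 2-[(3S,6R)-6-{(R)-3-[(tert-butyldiphenylsilyl)oxy]-2-methylpropyl}-4,6-dimethyl-3,6-dihydro-1,2-dioxin-3-yl]acetate F9.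
- In F9 both carbon arms at C3 and C6 shield the same face of the C4=C5 alkene, so diimide should add from the open face and come back to the route at 15.

**Further compounds**

F1 | step 9 | (R)-5-[(tert-butyldiphenylsilyl)oxy]-4-methylpent-1-en-2-yl trifluoromethanesulfonate | C=C(OS(=O)(=O)C(F)(F)F)C[C@@H](C)CO[Si](c1ccccc1)(c1ccccc1)C(C)(C)C
F2 | step 9 | methyl (R,E)-5-iodo-4-methylpent-2-enoate | IC[C@H](C)/C=C/C(=O)OC
F3 | step 9 | [(2R,3E)-5-methoxy-2-methyl-5-oxopent-3-en-1-yl]zinc iodide | I[Zn]C[C@H](C)/C=C/C(=O)OC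
F4 | step 9 | methyl (2E,4S,8R)-9-[(tert-butyldiphenylsilyl)oxy]-4,8-dimethyl-6-methylidenenon-2-enoate | C=C(C[C@@H](C)CO[Si](c1ccccc1)(c1ccccc1)C(C)(C)C)C[C@H](C)/C=C/C(=O)OC
F5 | step 9 | methyl (2E,4S,8R)-9-[(tert-butyldiphenylsilyl)oxy]-4,6,8-trimethyl-6-[(triethylsilyl)peroxy]non-2-enoate (both C6 epimers) | CC[Si](CC)(CC)OOC(C)(C[C@@H](C)CO[Si](c1ccccc1)(c1ccccc1)C(C)(C)C)C[C@H](C)/C=C/C(=O)OC
F6 | step 9 | methyl (2E,4S,8R)-9-[(tert-butyldiphenylsilyl)oxy]-6-hydroperoxy-4,6,8-trimethylnon-2-enoate (both C6 epimers) | OOC(C)(C[C@@H](C)CO[Si](c1ccccc1)(c1ccccc1)C(C)(C)C)C[C@H](C)/C=C/C(=O)OC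
F7 | step 7 | 2-propenyl ether of (1R,2S)-2-phenylcyclohexan-1-ol | C=C(C)O[C@@H]1CCCC[C@H]1c1ccccc1
F8 | step 7 | methyl (S)-3-[(2-{[(1R,2S)-2-phenylcyclohexyl]oxy}propan-2-yl)peroxy]-4-[(trimethylsilyl)methyl]pent-4-enoate | C=C(C[Si](C)(C)C)[C@@H](OOC(C)(C)O[C@@H]1CCCC[C@H]1c1ccccc1)CC(=O)OC
F9 | step 10 | methyl 2-[(3S,6R)-6-{(R)-3-[(tert-butyldiphenylsilyl)oxy]-2-methylpropyl}-4,6-dimethyl-3,6-dihydro-1,2-dioxin-3-yl]acetate | CC(C)(C)[Si](c1ccccc1)(c1ccccc1)OC[C@H](C)C[C@]1(C)C=C(C)[C@H](CC(=O)OC)OO1
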